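## Retrosynthetic overview

1. Both aryl C–O–S bonds are made last: 30 ⇐ phenol 28 by para C–H sulfatoxylation (the new C–O bond) plus O-sulfation; 28 ⇐ methyl ether 27.
2. Ring B is annulated onto ring A with the side chain already in place: 27 ⇐ enedione 18 (Robinson annulation of dione 15 with ethyl vinyl ketone); the C9 arylmethyl group, the C8 methyl and the C4 methylene follow.
3. The CH2–CH2 link: 15 ⇐ aldehyde 12 + cyclohexane-1,3-dione (reductive alkylation).
4. Lower unit: 12 ⇐ allylic alcohol 10 (Claisen rearrangement creates quaternary C9′) ⇐ dienynone 7 (intramolecular Diels–Alder) ⇐ isobutyraldehyde and methyl acrylate.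
5. Ring order: rings C and D together (Diels–Alder), ring A enters intact as cyclohexane-1,3-dione, ring B last (Robinson annulation).

Notation: upper decalin atoms are C1–C10 (C4 ends as C=CH2, C5 = quaternary ring-fusion carbon bearing the link, C10 = ring-fusion CH, C9 = quaternary carbon bearing CH3 and arylmethyl, C8 = CH–CH3; β = face of the C5 side chain); lower decalin atoms carry primes (C9′ quaternary, C8′ CH–CH3, C10′=C1′ alkene, C5′ ring-fusion CH); Q = (1R,2S,4aS)-1,2,5,5-tetramethyl-1,2,3,4,4a,5,6,7-octahydronaphthalen-1-yl.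

Assumption: the target is the free bis(hydrogen sulfate) as drawn, released from its tetrabutylammonium salt on an acidic resin in the last step; racemic 8 and 9 are drawn as the enantiomer that is carried on.

## Route

Step 1
Reactants: 1 isobutyraldehyde (2-methylpropanal); 2 methyl acrylate
Product: 4 methyl 4,4-dimethyl-5-oxopentanoate, via enamine 3 (not isolated)
Conditions: pyrrolidine (1.1 eq), K2CO3, toluene, 0 °C → rt; then 2, MeCN, reflux; then AcOH/NaOAc/H2O, 50 °C
Reagents that add atoms: none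
Why: Stork enamine Michael addition; the fully substituted enamine carbon adds once to the acrylate and hydrolysis returns the aldehyde with the new quaternary carbon (no stereocentre).

Step 2
Reactants: 4 methyl 4,4-dimethyl-5-oxopentanoate
Product: 5 methyl (5E,7E)-4,4-dimethylnona-5,7-dienoate
Conditions: (E)-but-2-enyl(triphenyl)phosphonium bromide, n-BuLi, THF, −78 → 0 °C; then I2 (2 mol %), hexane, daylight, rt
Reagents that add atoms: (E)-but-2-enyl(triphenyl)phosphonium bromide, C/C=C/C[P+](c1ccccc1)(c1ccccc1)c1ccccc1.[Br-]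
Why: Wittig olefination with a semi-stabilised allylic ylide forms the diene, and iodine-catalysed equilibration converts the 5Z isomer into the 5E,7E diene needed for the cycloaddition (no stereocentre).

Step 3
Reactants: 5 methyl (5E,7E)-4,4-dimethylnona-5,7-dienoate
Product: 7 (8E,10E)-7,7-dimethyldodeca-8,10-dien-2-yn-4-one, via Weinreb amide 6 (not isolated)
Conditions: MeNH(OMe)·HCl (1.5 eq), i-PrMgCl (3 eq), THF, −20 °C; then prop-1-ynylmagnesium bromide (2 eq), 0 °C → rt; aq. NH4Cl
Reagents that add atoms: prop-1-ynylmagnesium bromide, CC#C[Mg]Br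
Why: Weinreb ketone synthesis run in one flask; the chelated tetrahedral adduct stops the alkynyl Grignard addition at the ynone (no stereocentre).

Step 4
Reactants: 7 (8E,10E)-7,7-dimethyldodeca-8,10-dien-2-yn-4-one
Product: 8 (4aRS,7RS)-4,4,7,8-tetramethyl-3,4,4a,7-tetrahydronaphthalen-1(2H)-one
Conditions: toluene (0.02 M), BHT (cat.), 130 °C, sealed tube, argon
Reagents that add atoms: none
Why: Intramolecular Diels–Alder reaction of the ynone with the tethered E,E-diene closes rings C and D at once; suprafacial addition to the diene puts H-4a and H-7 cis (the C5′/C8′ relation of the target), as a racemate.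

Step 5
Reactants: 8 (4aRS,7RS)-4,4,7,8-tetramethyl-3,4,4a,7-tetrahydronaphthalen-1(2H)-one
Product: 9 (4aRS,7RS)-4,4,7,8-tetramethyl-3,4,4a,5,6,7-hexahydronaphthalen-1(2H)-one
Conditions: H2 (1 atm), RhCl(PPh3)3 (5 mol %), benzene, rt
Reagents that add atoms: none
Why: Chemoselective homogeneous hydrogenation; the catalyst reduces the cis-disubstituted ring alkene and leaves the tetrasubstituted conjugated alkene, with no change at the stereocentres.

Step 6
Reactants: 9 (4aRS,7RS)-4,4,7,8-tetramethyl-3,4,4a,5,6,7-hexahydronaphthalen-1(2H)-one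
Product: 10 (1S,4aS,7S)-4,4,7,8-tetramethyl-1,2,3,4,4a,5,6,7-octahydronaphthalen-1-ol
Conditions: (R)-1-methyl-3,3-diphenyltetrahydro-1H,3H-pyrrolo[1,2-c][1,3,2]oxazaborole ((R)-Me-CBS, 0.2 eq), BH3·SMe2 (0.7 eq), toluene, −30 °C; MeOH; chromatography
Reagents that add atoms: none
Why: Corey–Bakshi–Shibata reduction under reagent control gives the 1S carbinol from both enantiomers of 9, so the 4aS,7S enone gives 10 and its antipode gives a separable diastereomer (a resolution, at most half of the material).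

Step 7
Reactants: 10 (1S,4aS,7S)-4,4,7,8-tetramethyl-1,2,3,4,4a,5,6,7-octahydronaphthalen-1-ol
Product: 12 2-Q-acetaldehyde, via allyl vinyl ether 11 (not isolated)
Conditions: ethyl vinyl ether (solvent), Hg(OAc)2 (0.2 eq), reflux; K2CO3, concentrate; then n-decane, 190 °C, sealed tube
Reagents that add atoms: ethyl vinyl ether, C=COCC
Why: Claisen rearrangement of the allyl vinyl ether ([3,3] shift, suprafacial) transfers the C1′–O configuration to the new quaternary C9′; the CH2CHO group arrives on the face of the former C–O bond, anti to the C8′ methyl, and the alkene moves to C10′=C1′.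

Step 8
Reactants: 12 2-Q-acetaldehyde; 13 cyclohexane-1,3-dione
Product: 15 2-(2-Q-ethyl)cyclohexane-1,3-dione, via alkylidene dione 14 (not isolated)
Conditions: L-proline (20 mol %), diethyl 2,6-dimethyl-1,4-dihydropyridine-3,5-dicarboxylate (Hantzsch ester, 1.1 eq), CH2Cl2, rt
Reagents that add atoms: none
Why: Three-component reductive alkylation (Knoevenagel condensation, then Hantzsch-ester transfer hydrogenation of the alkylidene dione) gives C-alkylation only; no new stereocentre.

Step 9
Reactants: 15 2-(2-Q-ethyl)cyclohexane-1,3-dione; 16 ethyl vinyl ketone (pent-1-en-3-one)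
Product: 18 (8aS)-5-methyl-8a-(2-Q-ethyl)-3,4,8,8a-tetrahydronaphthalene-1,6(2H,7H)-dione, via triketone 17 (not isolated)
Conditions: 16 (1.5 eq), Et3N (10 mol %), EtOAc, rt; evaporate; L-phenylalanine (1 eq), (1S)-(+)-camphor-10-sulfonic acid (0.5 eq), DMF, 30 → 70 °C
Reagents that add atoms: none
Why: Robinson annulation (Michael addition, then amino-acid-mediated Hajos–Parrish-type enamine aldol condensation) forms ring B; L-phenylalanine differentiates the two ring carbonyls and sets quaternary C5 (S at C8a of 18), the sense it gives in the S series of Wieland–Miescher-type ketones.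

Step 10
Reactants: 18 (8aS)-5-methyl-8a-(2-Q-ethyl)-3,4,8,8a-tetrahydronaphthalene-1,6(2H,7H)-dione
Product: 19 C4 ethylene ketal of 18
Conditions: ethane-1,2-diol (5 eq), TsOH·H2O (5 mol %), 4 Å molecular sieves, CH2Cl2, rt
Reagents that add atoms: ethane-1,2-diol, OCCO
Why: Chemoselective ketalisation; the saturated C4 ketone reacts and the less electrophilic conjugated C8 ketone does not, with no change at the stereocentres.

Step 11
Reactants: 19 C4 ethylene ketal of 18; 20 2-methoxybenzyl bromide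
Product: 23 9β-(2-methoxybenzyl) cis-decalin ketal ketone, via silyl enol ether 21 (not isolated), via lithium enolate 22 (not isolated)
Conditions: [(Ph3P)CuH]6 (10 mol %), PhMe2SiH (1.5 eq), toluene, rt → 40 °C; filter, concentrate; MeLi (1.1 eq), THF, 0 °C; then 20 (1.5 eq), DMPU, −78 → 0 °C
Reagents that add atoms: none
Why: Tandem conjugate reduction–enolate alkylation; copper hydride delivers hydride to C10 syn to the angular C5 chain (cis ring fusion, trapped as the silyl enol ether), MeLi unmasks the regiodefined lithium enolate, and benzylation at C9 on the convex β-face, anti to the pseudoaxial C10–C1 bond, puts the arylmethyl group cis to H-10.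

Step 12
Reactants: 23 9β-(2-methoxybenzyl) cis-decalin ketal ketone
Product: 24 C8-methylidene ketal
Conditions: Ph3PCH3Br (4 eq), KOtBu (3.8 eq), toluene, 90 °C
Reagents that add atoms: methyl(triphenyl)phosphonium bromide, C[P+](c1ccccc1)(c1ccccc1)c1ccccc1.[Br-]
Why: Wittig methylenation with the small, unstabilised ylide at elevated temperature converts the neopentyl C8 ketone into the exocyclic alkene; no stereocentre changes.

Step 13
Reactants: 24 C8-methylidene ketal
Product: 25 8β-methyl ketal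
Conditions: H2 (4 atm), RhCl(PPh3)3 (10 mol %), benzene/EtOH (1:1), 40 °C
Reagents that add atoms: none
Why: Homogeneous hydrogenation reduces only the 1,1-disubstituted exocyclic alkene (the trisubstituted C10′=C1′ bond is inert); in the ring B chair that keeps the bulky ketal carbon equatorial the 9β-arylmethyl group is axial and shields the β-face, so hydrogen adds from the α-face and the new methyl is 8β.

Step 14
Reactants: 25 8β-methyl ketal
Product: 26 C4 ketone
Conditions: PPTS (0.3 eq), acetone/H2O (9:1), 60 °C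
Reagents that add atoms: water, O
Why: Mild acid-catalysed ketal hydrolysis frees the C4 ketone without isomerising the trisubstituted alkene; no stereocentre changes.

Step 15
Reactants: 26 C4 ketone
Product: 27 1-{[(1S,2S,4aR,8aR)-1,2-dimethyl-5-methylidene-4a-(2-Q-ethyl)decahydronaphthalen-1-yl]methyl}-2-methoxybenzene
Conditions: Ph3PCH3Br (5 eq), KOtBu (4.8 eq), toluene, 100 °C
Reagents that add atoms: methyl(triphenyl)phosphonium bromide, C[P+](c1ccccc1)(c1ccccc1)c1ccccc1.[Br-]
Why: Wittig methylenation of the hindered C4 ketone next to quaternary C5 installs the exocyclic methylene; no stereocentre changes.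

Step 16
Reactants: 27 methyl ether
Product: 28 2-{[(1S,2S,4aR,8aR)-1,2-dimethyl-5-methylidene-4a-(2-Q-ethyl)decahydronaphthalen-1-yl]methyl}phenol
Conditions: NaSEt (6 eq), DMF, 130 °C; aq. NH4Cl
Reagents that add atoms: none
Why: SN2 O-demethylation of the aryl methyl ether by thiolate; the purely basic conditions leave both alkenes in place.

Step 17
Reactants: 28 phenol
Product: 30 target bis(hydrogen sulfate) CNP0439949.2, via aryl monosulfate 29 (not isolated)
Conditions: Bu4NOH (1.0 eq, in MeOH), evaporate and dry; (Bu4N)2S2O8 (1.2 eq), MeCN/THF (3:1), 0 °C → rt, dark, argon; then SO3·NMe3 (4 eq), 45 °C; Dowex 50W (H+ form), MeOH/H2O, 0 °C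
Reagents that add atoms: bis(tetrabutylammonium) peroxydisulfate, CCCC[N+](CCCC)(CCCC)CCCC.CCCC[N+](CCCC)(CCCC)CCCC.[O-]S(=O)(=O)OOS(=O)(=O)[O-]; sulfur trioxide–trimethylamine, C[N+](C)(C)S(=O)(=O)[O-]
Why: Proposed new method: a homogeneous, non-aqueous Elbs-type para C–H sulfatoxylation telescoped with O-sulfation — the naked tetrabutylammonium phenolate of 28 attacks the O–O bond of peroxydisulfate through its free para carbon, the dienone tautomerises to the phenolate of monosulfate 29, and SO3·NMe3 sulfates that oxygen, so both aryl C–O–S bonds form in one flask; in the dark at room temperature without metal no sulfate radical should form, so the two alkenes should be spared; closest known reactions are the Elbs persulfate oxidation of water-soluble phenols in aqueous alkali and SO3–amine sulfation of phenols.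

## Compound list

1 | isobutyraldehyde (2-methylpropanal) | CC(C)C=O | starting material
2 | methyl acrylate | C=CC(=O)OC | starting material
3 | 1-(2-methylprop-1-en-1-yl)pyrrolidine | CC(C)=CN1CCCC1 | intermediate (not isolated)
4 | methyl 4,4-dimethyl-5-oxopentanoate | COC(=O)CCC(C)(C)C=O | intermediate
5 | methyl (5E,7E)-4,4-dimethylnona-5,7-dienoate | COC(=O)CCC(C)(C)/C=C/C=C/C | intermediate
6 | (5E,7E)-N-methoxy-N,4,4-trimethylnona-5,7-dienamide | CON(C)C(=O)CCC(C)(C)/C=C/C=C/C | intermediate (not isolated)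
7 | (8E,10E)-7,7-dimethyldodeca-8,10-dien-2-yn-4-one | CC#CC(=O)CCC(C)(C)/C=C/C=C/C | intermediate
8 | (4aRS,7RS)-4,4,7,8-tetramethyl-3,4,4a,7-tetrahydronaphthalen-1(2H)-one (H-4a and H-7 cis; racemate) | CC1=C2C(=O)CCC(C)(C)[C@@H]2C=C[C@@H]1C | intermediate
9 | (4aRS,7RS)-4,4,7,8-tetramethyl-3,4,4a,5,6,7-hexahydronaphthalen-1(2H)-one (racemate) | CC1=C2C(=O)CCC(C)(C)[C@@H]2CC[C@@H]1C | intermediate
10 | (1S,4aS,7S)-4,4,7,8-tetramethyl-1,2,3,4,4a,5,6,7-octahydronaphthalen-1-ol | CC1=C2[C@@H](O)CCC(C)(C)[C@@H]2CC[C@@H]1C | intermediate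
11 | (1S,4aS,7S)-1-(ethenyloxy)-4,4,7,8-tetramethyl-1,2,3,4,4a,5,6,7-octahydronaphthalene | CC1=C2[C@@H](OC=C)CCC(C)(C)[C@@H]2CC[C@@H]1C | intermediate (not isolated)
12 | 2-[(1R,2S,4aS)-1,2,5,5-tetramethyl-1,2,3,4,4a,5,6,7-octahydronaphthalen-1-yl]acetaldehyde (Q–CH2–CHO) | O=CC[C@@]1(C)C2=CCCC(C)(C)[C@@H]2CC[C@@H]1C | intermediate
13 | cyclohexane-1,3-dione | O=C1CCCC(=O)C1 | starting material
14 | 2-(2-Q-ethylidene)cyclohexane-1,3-dione | O=C1CCCC(=O)C1=CC[C@@]1(C)C2=CCCC(C)(C)[C@@H]2CC[C@@H]1C | intermediate (not isolated)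
15 | 2-(2-Q-ethyl)cyclohexane-1,3-dione | O=C1CCCC(=O)C1CC[C@@]1(C)C2=CCCC(C)(C)[C@@H]2CC[C@@H]1C | intermediate
16 | ethyl vinyl ketone (pent-1-en-3-one) | C=CC(=O)CC | starting material
17 | 2-(2-Q-ethyl)-2-(3-oxopentyl)cyclohexane-1,3-dione | CCC(=O)CCC1(CC[C@@]2(C)C3=CCCC(C)(C)[C@@H]3CC[C@@H]2C)C(=O)CCCC1=O | intermediate (not isolated)
18 | (8aS)-5-methyl-8a-(2-Q-ethyl)-3,4,8,8a-tetrahydronaphthalene-1,6(2H,7H)-dione | O=C1CCCC2=C(C)C(=O)CC[C@]12CC[C@@]1(C)C2=CCCC(C)(C)[C@@H]2CC[C@@H]1C | intermediate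
19 | C4 ethylene ketal of 18: (8′aS)-5′-methyl-8′a-(2-Q-ethyl)-3′,4′,8′,8′a-tetrahydro-2′H-spiro[1,3-dioxolane-2,1′-naphthalen]-6′(7′H)-one | O1CCOC12CCCC3=C(C)C(=O)CC[C@]23CC[C@@]1(C)C2=CCCC(C)(C)[C@@H]2CC[C@@H]1C | intermediate
20 | 2-methoxybenzyl bromide (1-(bromomethyl)-2-methoxybenzene) | COc1ccccc1CBr | starting material
21 | dimethyl(phenyl)silyl enol ether of the cis-fused ketone: C4 ethylene ketal, C8(OSiMe2Ph)=C9(CH3), 10β-H, 5β-(2-Q-ethyl) | O1CCOC12CCC[C@@H]3C(C)=C(O[Si](C)(C)c4ccccc4)CC[C@]23CC[C@@]1(C)C2=CCCC(C)(C)[C@@H]2CC[C@@H]1C | intermediate (not isolated)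
22 | lithium enolate corresponding to 21 (C8–OLi, C8=C9) | O1CCOC12CCC[C@@H]3C(C)=C(O[Li])CC[C@]23CC[C@@]1(C)C2=CCCC(C)(C)[C@@H]2CC[C@@H]1C | intermediate (not isolated)
23 | cis-decalin ketal ketone: C4 ethylene ketal, C8 ketone, 5β-(2-Q-ethyl), 10β-H, 9α-CH3, 9β-(2-methoxybenzyl) | O1CCOC12CCC[C@H]3[C@]2(CC[C@@]2(C)C4=CCCC(C)(C)[C@@H]4CC[C@@H]2C)CCC(=O)[C@]3(C)Cc2ccccc2OC | intermediate
24 | as 23 with C8=CH2 in place of the ketone | O1CCOC12CCC[C@H]3[C@]2(CC[C@@]2(C)C4=CCCC(C)(C)[C@@H]4CC[C@@H]2C)CCC(=C)[C@]3(C)Cc2ccccc2OC | intermediate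
25 | as 24 with 8β-CH3 (8α-H) | O1CCOC12CCC[C@H]3[C@]2(CC[C@@]2(C)C4=CCCC(C)(C)[C@@H]4CC[C@@H]2C)CC[C@H](C)[C@]3(C)Cc2ccccc2OC | intermediate
26 | C4 ketone: 5β-(2-Q-ethyl), 10β-H, 9α-CH3, 9β-(2-methoxybenzyl), 8β-CH3 | O=C1CCC[C@H]3[C@]1(CC[C@@]2(C)C4=CCCC(C)(C)[C@@H]4CC[C@@H]2C)CC[C@H](C)[C@]3(C)Cc2ccccc2OC | intermediate
27 | 1-{[(1S,2S,4aR,8aR)-1,2-dimethyl-5-methylidene-4a-(2-Q-ethyl)decahydronaphthalen-1-yl]methyl}-2-methoxybenzene | C=C1CCC[C@H]3[C@]1(CC[C@@]2(C)C4=CCCC(C)(C)[C@@H]4CC[C@@H]2C)CC[C@H](C)[C@]3(C)Cc2ccccc2OC | intermediate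
28 | 2-{[(1S,2S,4aR,8aR)-1,2-dimethyl-5-methylidene-4a-(2-Q-ethyl)decahydronaphthalen-1-yl]methyl}phenol | C=C1CCC[C@H]3[C@]1(CC[C@@]2(C)C4=CCCC(C)(C)[C@@H]4CC[C@@H]2C)CC[C@H](C)[C@]3(C)Cc2ccccc2O | intermediate
29 | 4-hydroxy-3-{[(1S,2S,4aR,8aR)-1,2-dimethyl-5-methylidene-4a-(2-Q-ethyl)decahydronaphthalen-1-yl]methyl}phenyl hydrogen sulfate (tetrabutylammonium salt in the flask) | C=C1CCC[C@H]3[C@]1(CC[C@@]2(C)C4=CCCC(C)(C)[C@@H]4CC[C@@H]2C)CC[C@H](C)[C@]3(C)Cc2cc(OS(=O)(=O)O)ccc2O | intermediate (not isolated)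
30 | 2-{[(1S,2S,4aR,8aR)-1,2-dimethyl-5-methylidene-4a-(2-Q-ethyl)decahydronaphthalen-1-yl]methyl}-1,4-phenylene bis(hydrogen sulfate) (CNP0439949.2) | C=C1CCC[C@H]2[C@]1(CC[C@@]1(C)C3=CCCC(C)(C)[C@@H]3CC[C@@H]1C)CC[C@H](C)[C@]2(C)Cc1cc(OS(=O)(=O)O)ccc1OS(=O)(=O)O | target

## Step count and risks

Total step count: 17. Longest linear sequence: 17 (steps 1 to 17 from isobutyraldehyde; 13, 16 and 20 enter as bought).

The three steps most likely to fail:

Step 17 (the proposed new C–O bond formation). Persulfate may over-oxidise the electron-rich product, attack ortho, or stall. The fallback uses known chemistry, sets out from 28 and comes back at 30. Phenol 28 is oxidised with potassium nitrosodisulfonate ON(SO3K)2 (Teuber oxidation; KH2PO4 buffer, acetone/water, rt) to the 2-substituted 1,4-benzoquinone F1. Aqueous Na2S2O4 in Et2O reduces it to the hydroquinone F2. SO3·pyridine in pyridine at 40 °C then sulfates both hydroxyls, and the same acidic ion exchange gives 30.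

Step 13 (configuration at C8). Hydrogen may add from the β-face and give the 8α-methyl epimer. The fallback places C8 under thermodynamic rather than kinetic control, sets out from 24 and comes back at 25. Alkene 24 is hydroborated with 9-borabicyclo[3.3.1]nonane (THF, 60 °C) and oxidised (NaOH/H2O2) to the primary alcohol F3 (C8 epimers). Dess–Martin periodinane oxidation, then K2CO3 in MeOH at rt, equilibrates the formyl group to the 8β-aldehyde F4; whether 8β is the favoured epimer is a conformational estimate, not a certainty. Wolff–Kishner reduction (N2H4·H2O, KOH, diethylene glycol, 130 → 200 °C) turns the formyl group into the methyl group of 25.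

Step 11 (one-flask reduction and benzylation of a hindered tetrasubstituted enone). The copper hydride may be too slow, or the enolate regeneration and alkylation may be inefficient. The fallback separates the two events, sets out from 19 and comes back at 23. Enone 19 is hydrogenated (H2 1 atm, 5 % Pd/C, EtOAc/Et3N, stopped after one equivalent) to the isolated cis-fused ketone F5. KOtBu in t-BuOH/THF (0 °C → rt) then forms the more substituted potassium enolate, and 20 benzylates it at C9 on the convex face to give 23. This fallback does not correct a wrong facial selectivity at C9; that would need the two C9 substituents introduced in the opposite order.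

Further compounds

F1 | step 17 | 2-{[(1S,2S,4aR,8aR)-1,2-dimethyl-5-methylidene-4a-(2-Q-ethyl)decahydronaphthalen-1-yl]methyl}cyclohexa-2,5-diene-1,4-dione | C=C1CCC[C@H]3[C@]1(CC[C@@]2(C)C4=CCCC(C)(C)[C@@H]4CC[C@@H]2C)CC[C@H](C)[C@]3(C)CC2=CC(=O)C=CC2=O
F2 | step 17 | 2-{[(1S,2S,4aR,8aR)-1,2-dimethyl-5-methylidene-4a-(2-Q-ethyl)decahydronaphthalen-1-yl]methyl}benzene-1,4-diol | C=C1CCC[C@H]3[C@]1(CC[C@@]2(C)C4=CCCC(C)(C)[C@@H]4CC[C@@H]2C)CC[C@H](C)[C@]3(C)Cc2cc(O)ccc2O
F3 | step 13 | as 24 with C8–CH2OH in place of C8=CH2 (mixture of C8 epimers) | O1CCOC12CCC[C@H]3[C@]2(CC[C@@]2(C)C4=CCCC(C)(C)[C@@H]4CC[C@@H]2C)CCC(CO)[C@]3(C)Cc2ccccc2OC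
F4 | step 13 | as 25 with 8β-CHO in place of 8β-CH3 | O1CCOC12CCC[C@H]3[C@]2(CC[C@@]2(C)C4=CCCC(C)(C)[C@@H]4CC[C@@H]2C)CC[C@H](C=O)[C@]3(C)Cc2ccccc2OC
F5 | step 11 | cis-fused ketal ketone: C4 ethylene ketal, C8 ketone, 5β-(2-Q-ethyl), 10β-H, C9–H(CH3) (C9 epimers) | O1CCOC12CCC[C@H]3[C@]2(CC[C@@]2(C)C4=CCCC(C)(C)[C@@H]4CC[C@@H]2C)CCC(=O)C3C
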